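**Plan**

- Numbering: oxolane O1, C2 (ring B, the aryl ether ring), C3 (Me), C4 (Me), C5 (ring C, free guaiacyl); ring A is the side-chain guaiacyl on carbinol C7, and C8 carries the ether oxygen.
- Retrosynthesis cuts, in order: the C8–O bond to ring B (with C7–OH taken back to a ketone), the C4 methyl (back to a C4 ketone through C4=CH2), the ring bond C2–C3, and finally the acetal bonds at C2.
- Enabling feature: C5 is an O-bearing benzylic carbon next to C4 at the carbonyl level, i.e. a mandelic acid carbinol, and C2 is an aryl aldehyde carbon joined to it through O1. So O1, C2 and C5 are the acetal of a 2,5-diaryl-1,3-dioxolan-4-one, and C2–C3 forms when its 4-ethylidene enol acetal undergoes a 1,3 O-to-C shift.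
- Forward: ring C glyoxylate, then (R)-mandelic acid, cis-dioxolanone with O-benzylvanillin, Z-ethylidene dioxolane, oxolan-3-one (the only ring-forming step), methylenation, hydrogenation with debenzylation, etherification of the ring B phenol with a lactate-derived keto tosylate, ketone reduction, desilylation.
- Stereochemistry: C5 from asymmetric transfer hydrogenation; C2 and C3 relayed from C5 in the rearrangement; C4 by hydrogenation anti to the aryl groups; C8 from ethyl (S)-lactate with one inversion; C7 by Felkin–Anh reduction.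

Key step: step 7

Assumption: RuCl(p-cymene)[(S,S)-TsDPEN] is taken to give the (R)-mandelate, the aryl group being recognised as in acetophenone reductions; if the sense is the opposite, the (R,R)-ligand is used and nothing else changes.

**Step 1**
Reactants: 1 4-bromo-2-methoxyphenol
Product: 2 (4-bromo-2-methoxyphenoxy)triisopropylsilane
Conditions: TIPSCl, imidazole, DMF, rt
Reagents that add atoms: chlorotriisopropylsilane, CC(C)[Si](Cl)(C(C)C)C(C)C
Why: Imidazole-promoted silylation of a phenol; the TIPS ether is chosen over smaller silyl groups because it has to survive LiOH, a phosphazene base and methanolic borohydride later.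

**Step 2**
Reactants: 2 (4-bromo-2-methoxyphenoxy)triisopropylsilane; 3 diethyl oxalate
Product: 5 ethyl 2-[3-methoxy-4-(triisopropylsilyloxy)phenyl]-2-oxoacetate, via aryllithium 4 (not isolated)
Conditions: n-BuLi, THF, −78 °C; cannulated into 3 (2 equiv), THF, −78 °C; 1 M HCl quench
Reagents that add atoms: none
Why: Bromine–lithium exchange followed by inverse addition to excess oxalate is the standard mono-acylation route to aryl glyoxylates, the tetrahedral adduct resisting a second addition at −78 °C.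

**Step 3**
Reactants: 5 ethyl 2-[3-methoxy-4-(triisopropylsilyloxy)phenyl]-2-oxoacetate
Product: 6 ethyl (R)-2-hydroxy-2-[3-methoxy-4-(triisopropylsilyloxy)phenyl]acetate
Conditions: RuCl(p-cymene)[(S,S)-TsDPEN] (1 mol %), HCO2H/Et3N (5:2), DMF, rt
Reagents that add atoms: none
Why: Noyori asymmetric transfer hydrogenation of an activated aryl ketone, in which the C–H/π contact between the guaiacyl ring and the cymene ligand fixes the face that receives hydride and so sets the future C5 as R.

**Step 4**
Reactants: 6 ethyl (R)-2-hydroxy-2-[3-methoxy-4-(triisopropylsilyloxy)phenyl]acetate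
Product: 7 (R)-2-hydroxy-2-[3-methoxy-4-(triisopropylsilyloxy)phenyl]acetic acid
Conditions: LiOH, THF/H2O, 0 °C; then 1 M HCl to pH 3
Reagents that add atoms: lithium hydroxide, [Li+].[OH-]
Why: Saponification of an α-hydroxy ester at 0 °C, conditions under which mandelates should not racemise and the hindered aryl silyl ether should hold.

**Step 5**
Reactants: 7 (R)-2-hydroxy-2-[3-methoxy-4-(triisopropylsilyloxy)phenyl]acetic acid; 8 4-benzyloxy-3-methoxybenzaldehyde
Product: 10 (2R,5R)-2-(4-benzyloxy-3-methoxyphenyl)-5-[3-methoxy-4-(triisopropylsilyloxy)phenyl]-1,3-dioxolan-4-one (2,5-cis), via bis(trimethylsilyl) mandelate 9 (not isolated)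
Conditions: (Me3Si)2NH, TMSCl (cat.), THF, rt, evaporate; then 8, TMSOTf (0.1 equiv), CH2Cl2, −78 °C; pyridine quench
Reagents that add atoms: none
Why: Noyori-type TMSOTf-catalysed acetalisation of a bis-silylated α-hydroxy acid with an aryl aldehyde, which under kinetic control at −78 °C should favour the 2,5-cis dioxolanone; the acetal centre is erased in step 7, so its epimer ratio is not critical.

**Step 6**
Reactants: 10 (2R,5R)-2-(4-benzyloxy-3-methoxyphenyl)-5-[3-methoxy-4-(triisopropylsilyloxy)phenyl]-1,3-dioxolan-4-one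
Product: 11 (2R,5R)-2-(4-benzyloxy-3-methoxyphenyl)-4-[(Z)-ethylidene]-5-[3-methoxy-4-(triisopropylsilyloxy)phenyl]-1,3-dioxolane (2,5-cis)
Conditions: TiCl4, TMEDA, Zn, PbCl2 (cat.), THF, 0 °C to rt; then 10 and CH3CHBr2, rt; aq. K2CO3/Et3N work-up, basic alumina
Reagents that add atoms: 1,1-dibromoethane, CC(Br)Br
Why: Takai–Utimoto alkylidenation of the lactone carbonyl by the reagent from CH3CHBr2, Zn and TiCl4, a reaction known for ethylidenation of the homologous dioxanones, is buffered by TMEDA so the acetal survives and should give the Z enol ether (methyl syn to O3), while any E isomer or acetal epimer would feed the same ion pair in step 7.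

**Step 7**
Reactants: 11 (2R,5R)-2-(4-benzyloxy-3-methoxyphenyl)-4-[(Z)-ethylidene]-5-[3-methoxy-4-(triisopropylsilyloxy)phenyl]-1,3-dioxolane
Product: 12 (2R,4S,5R)-5-(4-benzyloxy-3-methoxyphenyl)-4-methyl-2-[3-methoxy-4-(triisopropylsilyloxy)phenyl]oxolan-3-one (aryl groups cis, methyl trans to the ring B aryl group)
Conditions: Me2AlCl (2 equiv), CH2Cl2, −78 to −40 °C; aq. NaHCO3/Rochelle salt quench
Reagents that add atoms: none
Why: Me2AlCl binds the enol ether oxygen O3 of 11, the acetal C2–O3 bond ionises to a ring B para-benzyloxybenzylidene oxocarbenium ion (C2=O1) that stays tethered through O1 and C5 to a (Z)-aluminium enolate, and the enolate carbon adds to C2, forming C2–C3 and the oxolane as its C4 ketone. The closest known reaction type is the Petasis–Ferrier rearrangement of 4-alkylidene-1,3-dioxolanes and 4-alkylidene-1,3-dioxanes to oxolan-3-ones and oxan-4-ones. The single ring closes in a 5-(enolendo)-endo-trig mode at the oxocarbenium carbon, a geometry that is awkward for neutral acceptors but tolerated by these short-lived, strongly electrophilic ion pairs. C2 is set by the resident C5 centre through an envelope transition state that keeps both aryl groups pseudo-equatorial (2,5-cis), and C3 follows from the Z enolate geometry and, being alpha to the ketone, can settle trans to the C2 aryl group. The step needs C- rather than O-recombination and ionisation at C2–O3 rather than at the ring C benzylic C5–O1 bond: O-recombination only regenerates 11 whereas C–C bond formation is irreversible, and the para-benzyloxy group of ring B makes C2 by far the better cation site. C5 never becomes trigonal, so the configuration installed in step 3 should be carried into the ring unchanged.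

**Step 8**
Reactants: 12 (2R,4S,5R)-5-(4-benzyloxy-3-methoxyphenyl)-4-methyl-2-[3-methoxy-4-(triisopropylsilyloxy)phenyl]oxolan-3-one
Product: 13 (2R,3R,5S)-2-(4-benzyloxy-3-methoxyphenyl)-3-methyl-4-methylidene-5-[3-methoxy-4-(triisopropylsilyloxy)phenyl]oxolane
Conditions: Zn, CH2Br2, TiCl4, THF, 0 °C (pre-formed reagent); then 12, CH2Cl2, 0 °C to rt
Reagents that add atoms: dibromomethane, BrCBr
Why: Takai–Lombardo methylenation with the non-basic reagent from CH2Br2, Zn and TiCl4 is the method of choice for hindered, enolisable ketones, so the two stereocentres flanking the carbonyl should not epimerise.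

**Step 9**
Reactants: 13 (2R,3R,5S)-2-(4-benzyloxy-3-methoxyphenyl)-3-methyl-4-methylidene-5-[3-methoxy-4-(triisopropylsilyloxy)phenyl]oxolane
Product: 14 2-methoxy-4-[(2R,3R,4R,5S)-5-[3-methoxy-4-(triisopropylsilyloxy)phenyl]-3,4-dimethyloxolan-2-yl]phenol
Conditions: H2 (1 atm), Pd/C (10%), EtOAc, rt
Reagents that add atoms: none
Why: Heterogeneous catalytic hydrogenation, in which the alkene face syn to the two aryl groups (C5 aryl adjacent, C2 aryl across the ring) is shielded, so hydrogen should arrive from the face carrying only the C3 methyl and place the new C4 methyl cis to ring C and trans to the C3 methyl, while the benzyl ether is hydrogenolysed in the same operation.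

**Step 10**
Reactants: 15 ethyl (S)-lactate
Product: 16 (S)-2-hydroxy-N-methoxy-N-methylpropanamide
Conditions: MeNH(OMe)·HCl, i-PrMgCl, THF, −20 to 0 °C
Reagents that add atoms: N,O-dimethylhydroxylamine hydrochloride, CNOC.Cl
Why: Weinreb amide formation by aminolysis of the ester with ClMgN(OMe)Me generated in the flask, a reaction that does not touch the lactate stereocentre.

**Step 11**
Reactants: 2 (4-bromo-2-methoxyphenoxy)triisopropylsilane; 16 (S)-2-hydroxy-N-methoxy-N-methylpropanamide
Product: 18 (S)-2-hydroxy-1-[3-methoxy-4-(triisopropylsilyloxy)phenyl]propan-1-one, via arylmagnesium bromide 17 (not isolated)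
Conditions: 2 (2.5 equiv), Mg, THF, 50 °C; then 16, THF, 0 °C to rt; aq. NH4Cl
Reagents that add atoms: none
Why: Grignard addition to a Weinreb amide, in which the first equivalent deprotonates the hydroxyl and the second adds once to give a chelated tetrahedral adduct that releases the ketone only on work-up, so neither over-addition nor racemisation is expected.

**Step 12**
Reactants: 18 (S)-2-hydroxy-1-[3-methoxy-4-(triisopropylsilyloxy)phenyl]propan-1-one
Product: 19 (S)-1-[3-methoxy-4-(triisopropylsilyloxy)phenyl]-1-oxopropan-2-yl 4-methylbenzenesulfonate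
Conditions: TsCl, Et3N, DMAP (cat.), CH2Cl2, 0 °C
Reagents that add atoms: 4-methylbenzenesulfonyl chloride, Cc1ccc(cc1)S(Cl)(=O)=O
Why: O-Sulfonylation of a secondary alcohol turns the lactate hydroxyl into a leaving group with retention, since no bond to C8 is broken.

**Step 13**
Reactants: 14 2-methoxy-4-[(2R,3R,4R,5S)-5-[3-methoxy-4-(triisopropylsilyloxy)phenyl]-3,4-dimethyloxolan-2-yl]phenol; 19 (S)-1-[3-methoxy-4-(triisopropylsilyloxy)phenyl]-1-oxopropan-2-yl 4-methylbenzenesulfonate
Product: 20 (R)-2-{2-methoxy-4-[(2R,3R,4R,5S)-5-[3-methoxy-4-(triisopropylsilyloxy)phenyl]-3,4-dimethyloxolan-2-yl]phenoxy}-1-[3-methoxy-4-(triisopropylsilyloxy)phenyl]propan-1-one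
Conditions: BEMP (2-tert-butylimino-2-diethylamino-1,3-dimethylperhydro-1,3,2-diazaphosphorine), MeCN, 0 °C to rt
Reagents that add atoms: none
Why: Williamson-type SN2 displacement of an α-sulfonyloxy ketone by a phenoxide with inversion at C8 (S to R), the non-ionic phosphazene base forming the phenoxide without carbonate or hydroxide and so limiting enolisation of the keto tosylate and attack on the silyl ethers.

**Step 14**
Reactants: 20 (R)-2-{2-methoxy-4-[(2R,3R,4R,5S)-5-[3-methoxy-4-(triisopropylsilyloxy)phenyl]-3,4-dimethyloxolan-2-yl]phenoxy}-1-[3-methoxy-4-(triisopropylsilyloxy)phenyl]propan-1-one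
Product: 21 (1R,2R)-2-{2-methoxy-4-[(2R,3R,4R,5S)-5-[3-methoxy-4-(triisopropylsilyloxy)phenyl]-3,4-dimethyloxolan-2-yl]phenoxy}-1-[3-methoxy-4-(triisopropylsilyloxy)phenyl]propan-1-ol (threo)
Conditions: polymer-supported borohydride (BH4− form of Amberlite IRA-400), MeOH, 0 °C to rt
Reagents that add atoms: none
Why: Felkin–Anh reduction by a non-chelating quaternary ammonium borohydride, in which the aryloxy group lies anti to the incoming hydride and attack past the C8 hydrogen should give the threo (7R,8R) alcohol.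

**Step 15**
Reactants: 21 (1R,2R)-2-{2-methoxy-4-[(2R,3R,4R,5S)-5-[3-methoxy-4-(triisopropylsilyloxy)phenyl]-3,4-dimethyloxolan-2-yl]phenoxy}-1-[3-methoxy-4-(triisopropylsilyloxy)phenyl]propan-1-ol
Product: 22 4-[(1R,2R)-1-hydroxy-2-{4-[(2R,3R,4R,5S)-5-(4-hydroxy-3-methoxyphenyl)-3,4-dimethyloxolan-2-yl]-2-methoxyphenoxy}propyl]-2-methoxyphenol (CNP0171079.2)
Conditions: TBAF, AcOH, THF, 0 °C
Reagents that add atoms: none
Why: Fluoride cleavage of both aryl silyl ethers, buffered with acetic acid so that the phenols stay protonated and quinone methide formation from the para-hydroxybenzylic alcohol is avoided.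

**Compound list**

1 | 4-bromo-2-methoxyphenol | COc1cc(Br)ccc1O | starting material
2 | (4-bromo-2-methoxyphenoxy)triisopropylsilane | COc1cc(Br)ccc1O[Si](C(C)C)(C(C)C)C(C)C | intermediate
3 | diethyl oxalate | CCOC(=O)C(=O)OCC | starting material
4 | [3-methoxy-4-(triisopropylsilyloxy)phenyl]lithium | [Li]c1ccc(O[Si](C(C)C)(C(C)C)C(C)C)c(OC)c1 | intermediate
5 | ethyl 2-[3-methoxy-4-(triisopropylsilyloxy)phenyl]-2-oxoacetate | CCOC(=O)C(=O)c1ccc(O[Si](C(C)C)(C(C)C)C(C)C)c(OC)c1 | intermediate
6 | ethyl (R)-2-hydroxy-2-[3-methoxy-4-(triisopropylsilyloxy)phenyl]acetate | CCOC(=O)[C@H](O)c1ccc(O[Si](C(C)C)(C(C)C)C(C)C)c(OC)c1 | intermediate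
7 | (R)-2-hydroxy-2-[3-methoxy-4-(triisopropylsilyloxy)phenyl]acetic acid | OC(=O)[C@H](O)c1ccc(O[Si](C(C)C)(C(C)C)C(C)C)c(OC)c1 | intermediate
8 | 4-benzyloxy-3-methoxybenzaldehyde | COc1cc(C=O)ccc1OCc1ccccc1 | starting material
9 | trimethylsilyl (R)-2-[3-methoxy-4-(triisopropylsilyloxy)phenyl]-2-(trimethylsilyloxy)acetate | C[Si](C)(C)OC(=O)[C@H](O[Si](C)(C)C)c1ccc(O[Si](C(C)C)(C(C)C)C(C)C)c(OC)c1 | intermediate
10 | (2R,5R)-2-(4-benzyloxy-3-methoxyphenyl)-5-[3-methoxy-4-(triisopropylsilyloxy)phenyl]-1,3-dioxolan-4-one | COc1cc(ccc1OCc1ccccc1)[C@@H]1O[C@H](c2ccc(O[Si](C(C)C)(C(C)C)C(C)C)c(OC)c2)C(=O)O1 | intermediate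
11 | (2R,5R)-2-(4-benzyloxy-3-methoxyphenyl)-4-[(Z)-ethylidene]-5-[3-methoxy-4-(triisopropylsilyloxy)phenyl]-1,3-dioxolane | COc1cc(ccc1OCc1ccccc1)[C@@H]1O[C@H](c2ccc(O[Si](C(C)C)(C(C)C)C(C)C)c(OC)c2)/C(=C/C)O1 | intermediate
12 | (2R,4S,5R)-5-(4-benzyloxy-3-methoxyphenyl)-4-methyl-2-[3-methoxy-4-(triisopropylsilyloxy)phenyl]oxolan-3-one | COc1cc(ccc1OCc1ccccc1)[C@@H]1O[C@H](c2ccc(O[Si](C(C)C)(C(C)C)C(C)C)c(OC)c2)C(=O)[C@H]1C | intermediate
13 | (2R,3R,5S)-2-(4-benzyloxy-3-methoxyphenyl)-3-methyl-4-methylidene-5-[3-methoxy-4-(triisopropylsilyloxy)phenyl]oxolane | COc1cc(ccc1OCc1ccccc1)[C@@H]1O[C@H](c2ccc(O[Si](C(C)C)(C(C)C)C(C)C)c(OC)c2)C(=C)[C@H]1C | intermediate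
14 | 2-methoxy-4-[(2R,3R,4R,5S)-5-[3-methoxy-4-(triisopropylsilyloxy)phenyl]-3,4-dimethyloxolan-2-yl]phenol | COc1cc(ccc1O)[C@@H]1O[C@H](c2ccc(O[Si](C(C)C)(C(C)C)C(C)C)c(OC)c2)[C@H](C)[C@H]1C | intermediate
15 | ethyl (S)-lactate | CCOC(=O)[C@H](C)O | starting material
16 | (S)-2-hydroxy-N-methoxy-N-methylpropanamide | CON(C)C(=O)[C@H](C)O | intermediate
17 | [3-methoxy-4-(triisopropylsilyloxy)phenyl]magnesium bromide | Br[Mg]c1ccc(O[Si](C(C)C)(C(C)C)C(C)C)c(OC)c1 | intermediate
18 | (S)-2-hydroxy-1-[3-methoxy-4-(triisopropylsilyloxy)phenyl]propan-1-one | C[C@H](O)C(=O)c1ccc(O[Si](C(C)C)(C(C)C)C(C)C)c(OC)c1 | intermediate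
19 | (S)-1-[3-methoxy-4-(triisopropylsilyloxy)phenyl]-1-oxopropan-2-yl 4-methylbenzenesulfonate | C[C@H](OS(=O)(=O)c1ccc(C)cc1)C(=O)c1ccc(O[Si](C(C)C)(C(C)C)C(C)C)c(OC)c1 | intermediate
20 | (R)-2-{2-methoxy-4-[(2R,3R,4R,5S)-5-[3-methoxy-4-(triisopropylsilyloxy)phenyl]-3,4-dimethyloxolan-2-yl]phenoxy}-1-[3-methoxy-4-(triisopropylsilyloxy)phenyl]propan-1-one | COc1cc(ccc1O[C@H](C)C(=O)c1ccc(O[Si](C(C)C)(C(C)C)C(C)C)c(OC)c1)[C@@H]1O[C@H](c2ccc(O[Si](C(C)C)(C(C)C)C(C)C)c(OC)c2)[C@H](C)[C@H]1C | intermediate
21 | (1R,2R)-2-{2-methoxy-4-[(2R,3R,4R,5S)-5-[3-methoxy-4-(triisopropylsilyloxy)phenyl]-3,4-dimethyloxolan-2-yl]phenoxy}-1-[3-methoxy-4-(triisopropylsilyloxy)phenyl]propan-1-ol | COc1cc(ccc1O[C@H](C)[C@H](O)c1ccc(O[Si](C(C)C)(C(C)C)C(C)C)c(OC)c1)[C@@H]1O[C@H](c2ccc(O[Si](C(C)C)(C(C)C)C(C)C)c(OC)c2)[C@H](C)[C@H]1C | intermediate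
22 | 4-[(1R,2R)-1-hydroxy-2-{4-[(2R,3R,4R,5S)-5-(4-hydroxy-3-methoxyphenyl)-3,4-dimethyloxolan-2-yl]-2-methoxyphenoxy}propyl]-2-methoxyphenol | COc1cc([C@@H](O)[C@@H](C)Oc2ccc([C@@H]3O[C@H](c4ccc(O)c(OC)c4)[C@H](C)[C@H]3C)cc2OC)ccc1O | target

**Step count and risks**

Total: 15 steps. Longest linear sequence: 12 steps (steps 1–9, then 13–15); steps 10–12 form the side-chain branch, which also draws on compound 2.

Step 7 is the most likely to fail. Under the Lewis acid the ion pair may fragment instead of recombining (loss of the ring B aldehyde, or ionisation of the ring C benzylic C5–O1 bond with erosion of the C5 configuration), and the product ketone may enolise toward C5 or reopen. The fallback sets out from 11 and switches to a reductive rearrangement: i-Bu3Al in CH2Cl2 (−78 °C to rt) is a weaker Lewis acid and reduces the ketone in the flask by β-hydride transfer, so the ring is trapped as the aluminium alkoxide of 5-(4-benzyloxy-3-methoxyphenyl)-4-methyl-2-[3-methoxy-4-(triisopropylsilyloxy)phenyl]oxolan-3-ol F1 (carbinol configuration immaterial). Oxidation with Dess–Martin periodinane buffered by NaHCO3 then comes back to the route at 12.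

Step 9 is next. Aryl-anchored adsorption on the Pd surface may deliver hydrogen syn to the aryl groups (poor facial selectivity at C4). The double bond may migrate into the ring before it is reduced. The allylic, benzylic C5–O1 bond may be hydrogenolysed. The fallback sets out from 13 and separates the two events: metal-free, concerted syn reduction with diimide (2-nitrobenzenesulfonylhydrazide, Et3N, CH2Cl2, rt), governed by sterics alone and incapable of migration or hydrogenolysis, should give (2R,3R,4R,5S)-2-(4-benzyloxy-3-methoxyphenyl)-3,4-dimethyl-5-[3-methoxy-4-(triisopropylsilyloxy)phenyl]oxolane F2. Its benzyl ether is then removed over Pd/C under H2 in EtOAc, which comes back to the route at 14.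

Step 13 is third. Enolisation of the keto tosylate or of the product by the phenoxide would erode the C8 configuration, and silyl transfer from the activated ring A silyl ether to the phenoxide may compete. The fallback sets out from 14 and forms the ether before the ketone exists. Mitsunobu etherification with ethyl (S)-lactate 15 (PPh3, DIAD, THF, 0 °C to rt) should give, with inversion, ethyl (R)-2-{2-methoxy-4-[(2R,3R,4R,5S)-5-[3-methoxy-4-(triisopropylsilyloxy)phenyl]-3,4-dimethyloxolan-2-yl]phenoxy}propanoate F3. Treatment with MeNH(OMe)·HCl and i-PrMgCl (THF, −20 °C) converts it into the corresponding (R)-N-methoxy-N-methyl-2-aryloxypropanamide F4. Addition of aryllithium 4 (from 2, n-BuLi, THF, −78 °C) comes back to the route at 20.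

**Further compounds**

F1 | step 7 | 5-(4-benzyloxy-3-methoxyphenyl)-4-methyl-2-[3-methoxy-4-(triisopropylsilyloxy)phenyl]oxolan-3-ol (ring carbons configured as in 12) | COc1cc(ccc1OCc1ccccc1)[C@@H]1O[C@H](c2ccc(O[Si](C(C)C)(C(C)C)C(C)C)c(OC)c2)C(O)[C@H]1C
F2 | step 9 | (2R,3R,4R,5S)-2-(4-benzyloxy-3-methoxyphenyl)-3,4-dimethyl-5-[3-methoxy-4-(triisopropylsilyloxy)phenyl]oxolane | COc1cc(ccc1OCc1ccccc1)[C@@H]1O[C@H](c2ccc(O[Si](C(C)C)(C(C)C)C(C)C)c(OC)c2)[C@H](C)[C@H]1C
F3 | step 13 | ethyl (R)-2-{2-methoxy-4-[(2R,3R,4R,5S)-5-[3-methoxy-4-(triisopropylsilyloxy)phenyl]-3,4-dimethyloxolan-2-yl]phenoxy}propanoate | COc1cc(ccc1O[C@H](C)C(=O)OCC)[C@@H]1O[C@H](c2ccc(O[Si](C(C)C)(C(C)C)C(C)C)c(OC)c2)[C@H](C)[C@H]1C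
F4 | step 13 | (R)-N-methoxy-N-methyl-2-{2-methoxy-4-[(2R,3R,4R,5S)-5-[3-methoxy-4-(triisopropylsilyloxy)phenyl]-3,4-dimethyloxolan-2-yl]phenoxy}propanamide | COc1cc(ccc1O[C@H](C)C(=O)N(C)OC)[C@@H]1O[C@H](c2ccc(O[Si](C(C)C)(C(C)C)C(C)C)c(OC)c2)[C@H](C)[C@H]1C
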